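## Analysis of the target

Compound 18 is a 2-aryl-3-methyl-2,3-dihydro-1-benzofuran. Ring A (C3a, C4, C5, C6, C7, C7a) is fused to the dihydrofuran ring (O1, C2, C3), and ring B, a 3-hydroxy-4,5-dimethoxyphenyl group, sits on C2. Ring A carries O1 at C7a, a methoxy group at C7, an (E)-prop-1-enyl group at C5 and hydrogen at C4 and C6. The two stereocentres are adjacent, C2 (S, aryl) and C3 (S, methyl), with aryl and methyl trans on the five-membered ring. C2 is a benzylic ether carbon para to a ring B methoxy group and can ionise under acid. The propenylarene is sensitive to acid, oxidants and hydrogenation, and the free phenol to oxidation. The difficulty is to fix the absolute configuration of both centres and to assemble an electron-rich, tetrasubstituted ring A without acidic or oxidising steps after the centres exist, while keeping one of three ring B oxygens as a free hydroxyl. The strategy rests on one feature: O1 at C7a, methoxy at C7 and propenyl at C5 map onto positions 3, 4 and 6 of a 2-pyrone, while C3a and C4 are the two carbons of an alkyne joined to O1 through C2 and C3.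

## Retrosynthetic reasoning

**18 from 17.** The last disconnection is the O–Si bond of the ring B silyl ether. A silyl ether is chosen because it can be removed under buffered, nearly neutral conditions that spare C2 and the propenyl group. The triisopropylsilyl group is preferred to a smaller one because the route passes through a carbonate-mediated methylation and prolonged heating.

**17 from 15.** Ring A is cut at C3a–C7a and C4–C5. C3a and C4 become a terminal alkyne; C7a, C7, C6 and C5 become C3, C4, C5 and C6 of a 2-pyrone, whose lactone bridge is restored. This cut is chosen because the pyrone already carries every ring A substituent in its final form, because both rings close in one operation, and because the three-atom O1–C2–C3 tether leaves no regiochemical choice. The forward reaction must achieve a thermal intramolecular [4+2] cycloaddition and decarboxylative cycloreversion without touching the two stereocentres.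

**15 from 14.** The methyl group on the C4 oxygen of the pyrone is removed. This returns the pyrone to the enol of a cyclic 2,4-dione, which is what makes the next disconnection possible.

**14 from 13 and 7.** The bond between pyrone C3 and the ether oxygen is cut. The bond is made on the oxygen side, not at the benzylic carbon, because substitution at that carbon would risk ionisation and loss of configuration. A rhodium carbenoid from diazo compound 7 inserting into the O–H bond of alcohol 13 forms the ether under neutral conditions with the carbinol centre untouched. A metal-catalysed coupling of 13 with a 3-halopyrone was considered and set aside: it needs base and a metal that would also engage the terminal alkyne and the base-labile lactone.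

**13 from 9 and 11.** The C–C bond between the carbinol carbon (later C2) and the methyl-bearing carbon (later C3) is cut. One addition of a chiral allenylmetal reagent derived from 11 to aldehyde 9 sets both stereocentres and delivers the alkyne needed as dienophile. The anti adduct corresponds to the trans dihydrobenzofuran.

**7 from 6, 6 from 4, 4 from 1 and 2.** Diazo transfer leads back to hydroxypyrone 6. Its ring comes from dioxinone 4 by thermal acylketene formation and cyclisation, and 4 from acylation of the dienolate of 1 with acid chloride 2. Bringing the propenyl group in with 2 avoids strong-base chemistry on a pyrone methyl group once the alkyne is present.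

**9 from 8 and 11 from 10.** These are phenol protection and alcohol activation.

## Alternatives that were turned down

**Alternative 1: ring contraction of a flavanone.**
- Disconnection: the C3–C3a bond, with the dihydrofuran seen as a contracted chroman-4-one.
- Forward key step: the enantioenriched flavanone A2 is treated with PhI(OAc)2 and H2SO4 in trimethyl orthoformate. The carbon next to the carbonyl is iodinated, the ring A carbon shifts to it, and the trans ester A1 results.
- For: the reaction type is well established on flavanones, the trans outcome is inherent in the migration, and the precursor is simple.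
- Against: A1 carries an ester where a methyl group is needed, so reduction, activation and hydride displacement follow beside a benzylic ether. The bromide must then be coupled to give the propenyl group, and the mesylate that protects ring B from the oxidant must be removed. The stereocentre of A2 lies β to a ketone and can be lost by reversible retro-oxa-Michael ring opening in strong acid.
- Comparison: the key step has firmer precedent than the pyrone cycloaddition, and on that point this alternative is stronger. The chosen strategy offers instead a ring A built with all substituents final, stereocentres never exposed to acid or oxidant, and several fewer steps after the key step.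

**Alternative 2: palladium/norbornene annulation of an aryl iodide with an epoxide.**
- Disconnection: C3–C3a and O1–C7a, both at ring A.
- Forward key step: aryl iodide A4 and cis epoxide A5 react in a Catellani-type process (Pd(OAc)2, phosphine, norbornene, base). The ortho palladacycle opens A5 at the methyl-bearing carbon with inversion, and the alkoxide closes on the ipso carbon to give A3.
- For: it is the most convergent option, it is stereospecific (cis epoxide to trans product), and the methoxy group of A4 supplies the ortho blocking group the manifold needs.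
- Against: A5 is a 1,2-disubstituted epoxide, and attack must occur at the hindered non-benzylic carbon in preference to the electronically activated benzylic one. The wrong regiochemistry gives the isomeric ring system. An electron-rich aryl epoxide may also rearrange to a carbonyl compound under the conditions. The ester of A3 needs about three steps to become an (E)-propenyl group, and the acetal needs acid near C2.
- Comparison: in convergence this alternative is at least as strong. The chosen strategy offers a key step with no regiochemical choice and no metal.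

**Alternative 3: chiral acid hydroalkoxylation of a hydroxystilbene.**
- Disconnection: O1–C2.
- Forward key step: the achiral phenol A7 is protonated at C3 by a confined chiral imidodiphosphorimidate acid, and the phenol oxygen captures the C2 cation to give A6.
- For: both stereocentres come from an achiral substrate in one catalytic step, and only bromide coupling and ester cleavage follow. On step economy and use of chirality this is the stronger plan.
- Against: an enantiodetermining protonation at a carbon without a heteroatom, followed by capture of a ring-B-stabilised cation, must control two centres. The closure is reversible under acid, which would erode both. Friedel–Crafts cyclisation and dimerisation typical of propenylarenes compete.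
- Comparison: the chosen strategy is longer, but it installs the stereocentres by a dependable stoichiometric addition and keeps them as spectators in a neutral key step.

Key step: step 9

Remark on the chemistry: the sense of chirality transfer in step 6 is assumed to follow the accepted course (anti SN2' oxidative addition, transmetalation with retention, closed SE2' addition), by which the (R)-mesylate 11 leads to the S configuration at the methyl-bearing carbon.

## Route

Step 1
Reactants: 1 2,2,6-trimethyl-4H-1,3-dioxin-4-one; 2 (E)-but-2-enoyl chloride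
Product: 4 2,2-dimethyl-6-[(3E)-2-oxopent-3-en-1-yl]-4H-1,3-dioxin-4-one, via lithium dienolate 3 (not isolated)
Conditions: lithium diisopropylamide (2.1 equiv), 1 (2.1 equiv), THF, −78 °C; then 2 (1.0 equiv), −78 °C; aq. NH4Cl
Reagents that add atoms: none
Why: Kinetic deprotonation of the 6-methyl group gives the dienolate 3, which is acylated at its exocyclic γ-carbon by the acid chloride (Claisen-type C-acylation); the second equivalent of 3 is consumed in deprotonating the more acidic product, and 1,2-attack on the acid chloride is expected to outrun conjugate addition at −78 °C.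

Step 2
Reactants: 4 2,2-dimethyl-6-[(3E)-2-oxopent-3-en-1-yl]-4H-1,3-dioxin-4-one
Product: 6 4-hydroxy-6-[(1E)-prop-1-en-1-yl]-2H-pyran-2-one, via acylketene 5 (not isolated)
Conditions: toluene (0.05 M), 110 °C
Reagents that add atoms: none
Why: Thermal retro-[4+2] fragmentation of the dioxinone releases acetone and the acylketene 5, whose enolised ketone oxygen adds to the ketene carbon to close the 4-hydroxy-2-pyrone; this is the standard route from 6-(2-oxoalkyl)dioxinones to 6-substituted 4-hydroxy-2-pyrones and does not involve the E alkene.

Step 3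
Reactants: 6 4-hydroxy-6-[(1E)-prop-1-en-1-yl]-2H-pyran-2-one
Product: 7 3-diazo-6-[(1E)-prop-1-en-1-yl]-2H-pyran-2,4(3H)-dione
Conditions: 4-acetamidobenzenesulfonyl azide, Et3N, MeCN, 0 °C to rt
Reagents that add atoms: 4-acetamidobenzenesulfonyl azide, CC(=O)Nc1ccc(cc1)S(=O)(=O)N=[N+]=[N-]
Why: Regitz diazo transfer to the doubly activated C3 of the cyclic β-keto lactone, which is fully enolised and readily deprotonated by the amine; the analogous 6-methyl compound undergoes this reaction cleanly.

Step 4
Reactants: 8 3-hydroxy-4,5-dimethoxybenzaldehyde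
Product: 9 3,4-dimethoxy-5-(triisopropylsilyloxy)benzaldehyde
Conditions: TIPSCl, imidazole, DMF, rt
Reagents that add atoms: chlorotri(propan-2-yl)silane (TIPSCl), CC(C)[Si](Cl)(C(C)C)C(C)C
Why: Standard silylation of a phenol; the bulky silyl ether masks the one ring B oxygen that must end as a free hydroxyl and is expected to withstand carbonate and heat later.

Step 5
Reactants: 10 (R)-but-3-yn-2-ol
Product: 11 (R)-but-3-yn-2-yl methanesulfonate
Conditions: MsCl, Et3N, CH2Cl2, −78 to 0 °C
Reagents that add atoms: methanesulfonyl chloride, CS(=O)(=O)Cl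
Why: Sulfonylation at oxygen does not touch the stereocentre, so the R configuration is carried into the mesylate, which is used without long storage.

Step 6
Reactants: 9 3,4-dimethoxy-5-(triisopropylsilyloxy)benzaldehyde; 11 (R)-but-3-yn-2-yl methanesulfonate
Product: 13 (1S,2S)-1-[3,4-dimethoxy-5-(triisopropylsilyloxy)phenyl]-2-methylbut-3-yn-1-ol, via allenylindium reagent 12 (not isolated)
Conditions: Pd(dppf)Cl2 (5 mol %), InI (1.4 equiv), 11 (1.4 equiv), THF/HMPA 3:1, rt
Reagents that add atoms: none
Why: Marshall propargylation: zerovalent palladium formed in the flask opens 11 by anti SN2' oxidative addition, transmetalation to indium gives the configurationally defined allenylindium 12, and 12 adds to the aldehyde through a closed chair-like SE2' transition state with the aryl group turned away from the allenyl methyl group, which should give the anti adduct; the axial chirality of 12 sets the methyl-bearing carbon as S and the cyclic transition state relays it to the carbinol carbon, also S.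

Step 7
Reactants: 13 (1S,2S)-1-[3,4-dimethoxy-5-(triisopropylsilyloxy)phenyl]-2-methylbut-3-yn-1-ol; 7 3-diazo-6-[(1E)-prop-1-en-1-yl]-2H-pyran-2,4(3H)-dione
Product: 14 3-{(1S,2S)-1-[3,4-dimethoxy-5-(triisopropylsilyloxy)phenyl]-2-methylbut-3-yn-1-yloxy}-4-hydroxy-6-[(1E)-prop-1-en-1-yl]-2H-pyran-2-one
Conditions: Rh2(OAc)4 (2 mol %), PhF, 70 °C, slow addition of 7 to 13 (1.3 equiv; excess 13 recovered)
Reagents that add atoms: none
Why: Rhodium-carbenoid O–H insertion: Rh2(OAc)4 converts 7 into an electrophilic carbenoid at C3, the hydroxyl oxygen of 13 adds to give an oxonium ylide, and proton transfer with enolisation gives the 3-alkoxy-4-hydroxy-2-pyrone; no bond to the carbinol carbon is broken, so its configuration is retained, and insertion into O–H is normally much faster than addition of such carbenoids to alkynes or arenes.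

Step 8
Reactants: 14 3-{(1S,2S)-1-[3,4-dimethoxy-5-(triisopropylsilyloxy)phenyl]-2-methylbut-3-yn-1-yloxy}-4-hydroxy-6-[(1E)-prop-1-en-1-yl]-2H-pyran-2-one
Product: 15 3-{(1S,2S)-1-[3,4-dimethoxy-5-(triisopropylsilyloxy)phenyl]-2-methylbut-3-yn-1-yloxy}-4-methoxy-6-[(1E)-prop-1-en-1-yl]-2H-pyran-2-one
Conditions: Me2SO4 (1.2 equiv), K2CO3 (1.5 equiv), acetone, rt
Reagents that add atoms: dimethyl sulfate, COS(=O)(=O)OC
Why: O-Alkylation of a vinylogous acid: the pyronate formed with carbonate is methylated by the hard electrophile at O4, the usual outcome for 4-hydroxy-2-pyrones under these conditions; carbonate in dry acetone is too weak to affect the propargylic C–H or the triisopropylsilyl ether.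

Step 9
Reactants: 15 3-{(1S,2S)-1-[3,4-dimethoxy-5-(triisopropylsilyloxy)phenyl]-2-methylbut-3-yn-1-yloxy}-4-methoxy-6-[(1E)-prop-1-en-1-yl]-2H-pyran-2-one
Product: 17 (2S,3S)-2-[3,4-dimethoxy-5-(triisopropylsilyloxy)phenyl]-7-methoxy-3-methyl-5-[(1E)-prop-1-en-1-yl]-2,3-dihydro-1-benzofuran, via bridged lactone cycloadduct 16 (not isolated)
Conditions: 1,2-dichlorobenzene (0.01 M, degassed), BHT (10 mol %), 180 °C, sealed vessel
Reagents that add atoms: none
Why: On heating, the tethered alkyne adds across C3 and C6 of the 2-pyrone in an intramolecular [4+2] cycloaddition to give the bridged lactone 16, which loses CO2 in a retro-[4+2] step and aromatises. The closest known reaction type is the intramolecular Diels–Alder reaction of 2-pyrones with tethered alkynes with extrusion of CO2, together with the analogous cyclisation of 3-(alkynyloxy)pyridazines to dihydrobenzofurans with loss of N2. The dihydrofuran ring closes as the C3a–C7a bond forms, the three-atom O1–C2–C3 tether making it a five-membered ring fused at the diene terminus. Ring A closes through the pair of bonds C3a–C7a and C4–C5 and becomes aromatic on cycloreversion. No stereocentre is created in 17: the bridgehead centres of 16 vanish with the lactone bridge, and C2 and C3, set in step 6, are spectators under neutral thermal conditions. Regiochemistry is fixed by the tether, which places O1 at C7a, methoxy at C7 and propenyl at C5. The step needs periselectivity for the alkyne over the propenyl group and the diene it forms with the pyrone; intramolecularity, high dilution and a radical inhibitor should secure this.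

Step 10
Reactants: 17 (2S,3S)-2-[3,4-dimethoxy-5-(triisopropylsilyloxy)phenyl]-7-methoxy-3-methyl-5-[(1E)-prop-1-en-1-yl]-2,3-dihydro-1-benzofuran
Product: 18 5-{(2S,3S)-7-methoxy-3-methyl-5-[(1E)-prop-1-en-1-yl]-2,3-dihydro-1-benzofuran-2-yl}-2,3-dimethoxyphenol
Conditions: tetrabutylammonium fluoride, AcOH (1:1), THF, 0 °C
Reagents that add atoms: none
Why: Fluoride cleaves the aryl silyl ether through formation of the strong Si–F bond; buffering with AcOH keeps the phenoxide from oxidising and leaves the trans ring junction substituents and the propenyl group untouched.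

## Compound list

1 | 2,2,6-trimethyl-4H-1,3-dioxin-4-one | CC1=CC(=O)OC(C)(C)O1 | starting material
2 | (E)-but-2-enoyl chloride | C/C=C/C(=O)Cl | starting material
3 | lithium 2,2-dimethyl-6-methylidene-6H-1,3-dioxin-4-olate (lithium dienolate of 1) | [Li+].C=C1C=C([O-])OC(C)(C)O1 | intermediate
4 | 2,2-dimethyl-6-[(3E)-2-oxopent-3-en-1-yl]-4H-1,3-dioxin-4-one | C/C=C/C(=O)CC1=CC(=O)OC(C)(C)O1 | intermediate
5 | (6E)-octa-1,6-diene-1,3,5-trione (acylketene) | O=C=CC(=O)CC(=O)/C=C/C | intermediate
6 | 4-hydroxy-6-[(1E)-prop-1-en-1-yl]-2H-pyran-2-one | C/C=C/C1=CC(O)=CC(=O)O1 | intermediate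
7 | 3-diazo-6-[(1E)-prop-1-en-1-yl]-2H-pyran-2,4(3H)-dione | C/C=C/C1=CC(=O)C(=[N+]=[N-])C(=O)O1 | intermediate
8 | 3-hydroxy-4,5-dimethoxybenzaldehyde | O=Cc1cc(O)c(OC)c(OC)c1 | starting material
9 | 3,4-dimethoxy-5-(triisopropylsilyloxy)benzaldehyde | O=Cc1cc(O[Si](C(C)C)(C(C)C)C(C)C)c(OC)c(OC)c1 | intermediate
10 | (R)-but-3-yn-2-ol | C#C[C@@H](C)O | starting material
11 | (R)-but-3-yn-2-yl methanesulfonate | C#C[C@@H](C)OS(C)(=O)=O | intermediate
12 | (P)-buta-1,2-dien-1-yl(iodo)indium methanesulfonate (axial descriptor Sa) | C[CH]=[C@@]=[CH][In](I)OS(C)(=O)=O | intermediate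
13 | (1S,2S)-1-[3,4-dimethoxy-5-(triisopropylsilyloxy)phenyl]-2-methylbut-3-yn-1-ol | C#C[C@H](C)[C@H](O)c1cc(O[Si](C(C)C)(C(C)C)C(C)C)c(OC)c(OC)c1 | intermediate
14 | 3-{(1S,2S)-1-[3,4-dimethoxy-5-(triisopropylsilyloxy)phenyl]-2-methylbut-3-yn-1-yloxy}-4-hydroxy-6-[(1E)-prop-1-en-1-yl]-2H-pyran-2-one | C#C[C@H](C)[C@@H](c1cc(O[Si](C(C)C)(C(C)C)C(C)C)c(OC)c(OC)c1)OC1=C(O)C=C(/C=C/C)OC1=O | intermediate
15 | 3-{(1S,2S)-1-[3,4-dimethoxy-5-(triisopropylsilyloxy)phenyl]-2-methylbut-3-yn-1-yloxy}-4-methoxy-6-[(1E)-prop-1-en-1-yl]-2H-pyran-2-one | C#C[C@H](C)[C@@H](c1cc(O[Si](C(C)C)(C(C)C)C(C)C)c(OC)c(OC)c1)OC1=C(OC)C=C(/C=C/C)OC1=O | intermediate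
16 | bridged lactone cycloadduct: 5-methoxy-1-[(1E)-prop-1-en-1-yl]-2-oxabicyclo[2.2.2]octa-5,7-dien-3-one carrying a (2S,3S)-2-aryl-3-methyl-dihydrofuran ring fused through the ether oxygen at bridgehead C4 and through C8 (both bridgehead epimers) | C/C=C/C12OC(=O)C3(O[C@H](c4cc(O[Si](C(C)C)(C(C)C)C(C)C)c(OC)c(OC)c4)[C@@H](C)C3=C1)C(OC)=C2 | intermediate
17 | (2S,3S)-2-[3,4-dimethoxy-5-(triisopropylsilyloxy)phenyl]-7-methoxy-3-methyl-5-[(1E)-prop-1-en-1-yl]-2,3-dihydro-1-benzofuran | C/C=C/c1cc(OC)c2c(c1)[C@H](C)[C@@H](c1cc(O[Si](C(C)C)(C(C)C)C(C)C)c(OC)c(OC)c1)O2 | intermediate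
18 | 5-{(2S,3S)-7-methoxy-3-methyl-5-[(1E)-prop-1-en-1-yl]-2,3-dihydro-1-benzofuran-2-yl}-2,3-dimethoxyphenol | C/C=C/c1cc(OC)c2c(c1)[C@H](C)[C@@H](c1cc(O)c(OC)c(OC)c1)O2 | target

## Step count and least certain steps

Total step count: 10. Longest linear sequence: 7 steps (steps 1, 2, 3, 7, 8, 9, 10).

**Step 9 (key step).**
- Risk: the cycloaddition may be too slow at temperatures the precursor tolerates. A 3,4-dioxygenated pyrone is an electron-rich diene and the alkyne is unactivated, so the pair is poorly matched. Thermal ionisation or elimination at the benzylic ether carbon, or oligomerisation through the propenyl-substituted diene, could then compete.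
- Fallback (sets out from 13, returns at 17): the pyrone is replaced by a pyridazine, the azadiene for which this tether and ring fusion are established. 3,6-Dichloro-4-methoxypyridazine is coupled with (E)-prop-1-enylboronic acid pinacol ester (Pd(PPh3)4, Na2CO3, dioxane/water) at the chlorine remote from the methoxy group to give 3-chloro-4-methoxy-6-[(1E)-prop-1-en-1-yl]pyridazine F1. The sodium alkoxide of 13 (NaH, THF) displaces the remaining chloride by addition–elimination, which leaves the carbinol centre untouched, and gives 3-{(1S,2S)-1-[3,4-dimethoxy-5-(triisopropylsilyloxy)phenyl]-2-methylbut-3-yn-1-yloxy}-4-methoxy-6-[(1E)-prop-1-en-1-yl]pyridazine F2. Heating F2 in 1,2,4-trichlorobenzene at about 200 °C should bring about the inverse-demand intramolecular [4+2] cycloaddition and loss of N2, giving 17 with the same atom mapping.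

**Step 7.**
- Risk: diversion of the electrophilic carbenoid. Addition to the terminal alkyne (cyclopropene or furan formation) may compete with insertion into a hindered secondary O–H bond, as may insertion into the acidic enol O–H of the product, which is why 13 is used in excess and recovered.
- Fallback (sets out from 13, returns at 15): the alkyne is masked before the carbenoid step. The dianion of 13 (n-BuLi, THF, −78 °C) is silylated with Me3SiCl, any O-silylation being reversed on mildly acidic work-up, to give (1S,2S)-1-[3,4-dimethoxy-5-(triisopropylsilyloxy)phenyl]-2-methyl-4-(trimethylsilyl)but-3-yn-1-ol F3. Carbenoid insertion with 7 as in step 7 gives 3-{(1S,2S)-1-[3,4-dimethoxy-5-(triisopropylsilyloxy)phenyl]-2-methyl-4-(trimethylsilyl)but-3-yn-1-yloxy}-4-hydroxy-6-[(1E)-prop-1-en-1-yl]-2H-pyran-2-one F4. Methylation as in step 8 gives 3-{(1S,2S)-1-[3,4-dimethoxy-5-(triisopropylsilyloxy)phenyl]-2-methyl-4-(trimethylsilyl)but-3-yn-1-yloxy}-4-methoxy-6-[(1E)-prop-1-en-1-yl]-2H-pyran-2-one F5. AgNO3-catalysed protodesilylation in aqueous acetone then frees the alkyne and gives 15.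

**Step 8.**
- Risk: methylation at the lactone carbonyl oxygen of the ambident pyronate instead of O4. This would give the isomeric 2-methoxy-4-pyranone, which lacks the 2-pyrone diene. Base-induced loss of the silyl ether, followed by methylation of the freed phenol, is a second possibility.
- Fallback (sets out from 14, returns at 17): the methyl group is introduced after ring A exists, when only one oxygen can react. Acetylation of 14 (Ac2O, pyridine) gives 3-{(1S,2S)-1-[3,4-dimethoxy-5-(triisopropylsilyloxy)phenyl]-2-methylbut-3-yn-1-yloxy}-2-oxo-6-[(1E)-prop-1-en-1-yl]-2H-pyran-4-yl acetate F6, a less electron-rich diene. Heating as in step 9 should give (2S,3S)-2-[3,4-dimethoxy-5-(triisopropylsilyloxy)phenyl]-3-methyl-5-[(1E)-prop-1-en-1-yl]-2,3-dihydro-1-benzofuran-7-yl acetate F7. Selective cleavage of the aryl acetate (K2CO3, MeOH, 0 °C) gives (2S,3S)-2-[3,4-dimethoxy-5-(triisopropylsilyloxy)phenyl]-3-methyl-5-[(1E)-prop-1-en-1-yl]-2,3-dihydro-1-benzofuran-7-ol F8, and methylation of this single free phenol (MeI, K2CO3, acetone) gives 17.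

**Step 6.**
- Risk: incomplete anti selectivity and partial loss of enantiomeric purity. An aromatic aldehyde discriminates less well in the closed transition state than an α-branched aliphatic one, and the allenylpalladium or allenylindium species can racemise before it adds.
- Fallback (sets out from 9, returns at 13): catalyst-controlled allenylboration. Racemic 2-(buta-1,2-dien-1-yl)-4,4,5,5-tetramethyl-1,3,2-dioxaborolane F9, made from racemic but-3-yn-2-yl methyl carbonate and B2pin2 under copper catalysis (CuOtBu, Xantphos), is used in excess with 9 and a chiral binaphthyl-derived phosphoric acid (TRIP) in toluene at low temperature. The closed boron transition state gives the anti adduct, and the acid selects one enantiomer of the reagent and one aldehyde face, so that the appropriate enantiomer of the acid should give 13.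

## Further compounds

F1 | step 9 | 3-chloro-4-methoxy-6-[(1E)-prop-1-en-1-yl]pyridazine | C/C=C/c1cc(OC)c(Cl)nn1
F2 | step 9 | 3-{(1S,2S)-1-[3,4-dimethoxy-5-(triisopropylsilyloxy)phenyl]-2-methylbut-3-yn-1-yloxy}-4-methoxy-6-[(1E)-prop-1-en-1-yl]pyridazine | C#C[C@H](C)[C@@H](c1cc(O[Si](C(C)C)(C(C)C)C(C)C)c(OC)c(OC)c1)Oc1nnc(/C=C/C)cc1OC
F3 | step 7 | (1S,2S)-1-[3,4-dimethoxy-5-(triisopropylsilyloxy)phenyl]-2-methyl-4-(trimethylsilyl)but-3-yn-1-ol | C[Si](C)(C)C#C[C@H](C)[C@H](O)c1cc(O[Si](C(C)C)(C(C)C)C(C)C)c(OC)c(OC)c1
F4 | step 7 | 3-{(1S,2S)-1-[3,4-dimethoxy-5-(triisopropylsilyloxy)phenyl]-2-methyl-4-(trimethylsilyl)but-3-yn-1-yloxy}-4-hydroxy-6-[(1E)-prop-1-en-1-yl]-2H-pyran-2-one | C[Si](C)(C)C#C[C@H](C)[C@@H](c1cc(O[Si](C(C)C)(C(C)C)C(C)C)c(OC)c(OC)c1)OC1=C(O)C=C(/C=C/C)OC1=O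
F5 | step 7 | 3-{(1S,2S)-1-[3,4-dimethoxy-5-(triisopropylsilyloxy)phenyl]-2-methyl-4-(trimethylsilyl)but-3-yn-1-yloxy}-4-methoxy-6-[(1E)-prop-1-en-1-yl]-2H-pyran-2-one | C[Si](C)(C)C#C[C@H](C)[C@@H](c1cc(O[Si](C(C)C)(C(C)C)C(C)C)c(OC)c(OC)c1)OC1=C(OC)C=C(/C=C/C)OC1=O
F6 | step 8 | 3-{(1S,2S)-1-[3,4-dimethoxy-5-(triisopropylsilyloxy)phenyl]-2-methylbut-3-yn-1-yloxy}-2-oxo-6-[(1E)-prop-1-en-1-yl]-2H-pyran-4-yl acetate | C#C[C@H](C)[C@@H](c1cc(O[Si](C(C)C)(C(C)C)C(C)C)c(OC)c(OC)c1)OC1=C(OC(C)=O)C=C(/C=C/C)OC1=O
F7 | step 8 | (2S,3S)-2-[3,4-dimethoxy-5-(triisopropylsilyloxy)phenyl]-3-methyl-5-[(1E)-prop-1-en-1-yl]-2,3-dihydro-1-benzofuran-7-yl acetate | C/C=C/c1cc(OC(C)=O)c2c(c1)[C@H](C)[C@@H](c1cc(O[Si](C(C)C)(C(C)C)C(C)C)c(OC)c(OC)c1)O2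
F8 | step 8 | (2S,3S)-2-[3,4-dimethoxy-5-(triisopropylsilyloxy)phenyl]-3-methyl-5-[(1E)-prop-1-en-1-yl]-2,3-dihydro-1-benzofuran-7-ol | C/C=C/c1cc(O)c2c(c1)[C@H](C)[C@@H](c1cc(O[Si](C(C)C)(C(C)C)C(C)C)c(OC)c(OC)c1)O2
F9 | step 6 | racemic 2-(buta-1,2-dien-1-yl)-4,4,5,5-tetramethyl-1,3,2-dioxaborolane | CC=C=CB1OC(C)(C)C(C)(C)O1
A1 | alternative 1 | methyl (2S,3S)-5-bromo-2-[3,4-dimethoxy-5-(methylsulfonyloxy)phenyl]-7-methoxy-2,3-dihydro-1-benzofuran-3-carboxylate | Brc1cc(OC)c2c(c1)[C@H](C(=O)OC)[C@@H](c1cc(OS(C)(=O)=O)c(OC)c(OC)c1)O2
A2 | alternative 1 | (2S)-6-bromo-2-[3,4-dimethoxy-5-(methylsulfonyloxy)phenyl]-8-methoxy-2,3-dihydro-4H-chromen-4-one | O=C1C[C@@H](c2cc(OS(C)(=O)=O)c(OC)c(OC)c2)Oc2c(OC)cc(Br)cc12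
A3 | alternative 2 | methyl (2S,3S)-2-[3,4-dimethoxy-5-(methoxymethoxy)phenyl]-7-methoxy-3-methyl-2,3-dihydro-1-benzofuran-5-carboxylate | COC(=O)c1cc(OC)c2c(c1)[C@H](C)[C@@H](c1cc(OCOC)c(OC)c(OC)c1)O2
A4 | alternative 2 | methyl 4-iodo-3-methoxybenzoate | COC(=O)c1ccc(I)c(OC)c1
A5 | alternative 2 | (2R,3S)-2-[3,4-dimethoxy-5-(methoxymethoxy)phenyl]-3-methyloxirane (cis) | C[C@H]1[C@@H](c2cc(OCOC)c(OC)c(OC)c2)O1
A6 | alternative 3 | 5-[(2S,3S)-5-bromo-7-methoxy-3-methyl-2,3-dihydro-1-benzofuran-2-yl]-2,3-dimethoxyphenyl 2,2-dimethylpropanoate | Brc1cc(OC)c2c(c1)[C@H](C)[C@@H](c1cc(OC(=O)C(C)(C)C)c(OC)c(OC)c1)O2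
A7 | alternative 3 | 5-[(1E)-2-(5-bromo-2-hydroxy-3-methoxyphenyl)prop-1-en-1-yl]-2,3-dimethoxyphenyl 2,2-dimethylpropanoate | C/C(=C\c1cc(OC(=O)C(C)(C)C)c(OC)c(OC)c1)c1cc(Br)cc(OC)c1O
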